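**Plan**

- Retrosynthesis: the two MOM ethers and a traceless allyloxycarbonyl group at C3 are removed first; then the C3–C4 bond of ring C is cut (crossed benzoin), then the O1–C2 aryl ether bond, then C2–C3 (Darzens condensation) and the C6–prenyl bond (para-Claisen–Cope of an O-prenyl ether).
- Enabling feature: in ring C the C4 aryl ketone sits next to the C3 carbinol, which is an acyloin; in the ring-opened precursor C2 (benzylic, bound to O1, alpha to the C3 keto group) epimerises freely.
- Forward: the ring A salicylaldehyde (four steps from 2,4,6-trihydroxybenzaldehyde) and a racemic ring B chloro keto ester (from isovanillin) are joined at O1–C2. A chiral carbene then closes ring C at C3–C4, the ester is excised and the MOM groups are cleaved.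
- Stereochemistry: C2 comes from dynamic kinetic resolution by the chiral triazolium carbene during ring closure. C3 is set afterwards by ketonisation of an enediol to the more stable 2,3-trans isomer.

Key step: step 9

Assumption: which antipode of the aminoindanol-derived triazolium salt favours the (2R) series has to be found by experiment; the route is written for that enantiomer. The C3 configuration drawn for the cyclised ester (hydroxyl trans to ring B) is of no consequence, since C3 is reset in step 10.

**Route**

Step 1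
Reactants: 1 2,4,6-trihydroxybenzaldehyde
Product: 2 2,6-dihydroxy-4-methoxybenzaldehyde
Conditions: Me2SO4 (1.0 equiv), K2CO3 (1.0 equiv), acetone, 0 °C to rt
Reagents that add atoms: dimethyl sulfate, COS(=O)(=O)OC
Why: The 4-hydroxyl is the only one not held in a hydrogen bond to the formyl group and is the most acidic, so a Williamson methylation with one equivalent of a hard methylating agent should stop at the para ether.

Step 2
Reactants: 2 2,6-dihydroxy-4-methoxybenzaldehyde
Product: 3 2-hydroxy-4-methoxy-6-(methoxymethoxy)benzaldehyde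
Conditions: MOMCl (1.05 equiv), i-Pr2NEt, CH2Cl2, 0 °C
Reagents that add atoms: chloromethyl methyl ether, COCCl
Why: MOM etherification of one of the two equivalent ortho hydroxyls should stop after the first alkylation, because the remaining hydroxyl is then locked in a strong hydrogen bond to the aldehyde.

Step 3
Reactants: 3 2-hydroxy-4-methoxy-6-(methoxymethoxy)benzaldehyde; 4 prenyl bromide
Product: 5 4-methoxy-2-(methoxymethoxy)-6-[(3-methylbut-2-en-1-yl)oxy]benzaldehyde
Conditions: K2CO3, DMF, 50 °C
Reagents that add atoms: none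
Why: Carbonate in DMF deprotonates the chelated phenol, which is O-alkylated by the allylic bromide in a Williamson etherification.

Step 4
Reactants: 5 4-methoxy-2-(methoxymethoxy)-6-[(3-methylbut-2-en-1-yl)oxy]benzaldehyde
Product: 8 6-hydroxy-4-methoxy-2-(methoxymethoxy)-3-(3-methylbut-2-en-1-yl)benzaldehyde, via ortho dienone 6 (not isolated), via para dienone 7 (not isolated)
Conditions: PhNEt2, 190 °C, sealed tube, argon
Reagents that add atoms: none
Why: An aromatic Claisen rearrangement followed by a Cope shift (para-Claisen–Cope) should carry the prenyl group to the position para to the ether oxygen, which lies between the OMe and OMOM groups, and tautomerisation frees the phenol that becomes O1.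

Step 5
Reactants: 9 isovanillin
Product: 10 4-methoxy-3-(methoxymethoxy)benzaldehyde
Conditions: MOMCl, i-Pr2NEt, CH2Cl2, 0 °C to rt
Reagents that add atoms: chloromethyl methyl ether, COCCl
Why: Standard MOM etherification of an unhindered phenol.

Step 6
Reactants: 11 dichloroacetyl chloride; 12 allyl alcohol
Product: 13 allyl dichloroacetate
Conditions: pyridine, CH2Cl2, 0 °C
Reagents that add atoms: none
Why: Acylation of a primary alcohol by an acid chloride.

Step 7
Reactants: 10 4-methoxy-3-(methoxymethoxy)benzaldehyde; 13 allyl dichloroacetate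
Product: 16 allyl 3-chloro-3-[4-methoxy-3-(methoxymethoxy)phenyl]-2-oxopropanoate (racemic), via dichlorohydrin potassium alkoxide 14 (not isolated), via chloro glycidic ester 15 (not isolated)
Conditions: KOt-Bu (1.0 equiv), THF, −78 to 0 °C; aqueous NH4Cl; then CH2Cl2, rt; used crude
Reagents that add atoms: none
Why: A Darzens condensation gives the alpha-chloro glycidic ester, which should isomerise through the anisyl-stabilised benzylic cation and chloride return to the beta-chloro alpha-keto ester; no stereocontrol is needed because the racemate is wanted.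

Step 8
Reactants: 8 6-hydroxy-4-methoxy-2-(methoxymethoxy)-3-(3-methylbut-2-en-1-yl)benzaldehyde; 16 allyl 3-chloro-3-[4-methoxy-3-(methoxymethoxy)phenyl]-2-oxopropanoate
Product: 17 allyl 3-{[2-formyl-5-methoxy-3-(methoxymethoxy)-4-(3-methylbut-2-en-1-yl)phenyl]oxy}-3-[4-methoxy-3-(methoxymethoxy)phenyl]-2-oxopropanoate (racemic)
Conditions: K2CO3 (1.1 equiv), acetone, 0 °C to rt, short reaction time
Reagents that add atoms: none
Why: Williamson ether synthesis in which the phenoxide displaces a chloride that is both benzylic and alpha to a ketone, the most reactive class of alkyl halide toward SN2 attack; the new centre is racemic by design.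

Step 9
Reactants: 17 allyl 3-{[2-formyl-5-methoxy-3-(methoxymethoxy)-4-(3-methylbut-2-en-1-yl)phenyl]oxy}-3-[4-methoxy-3-(methoxymethoxy)phenyl]-2-oxopropanoate (racemic)
Product: 18 allyl (2R,3R)-3-hydroxy-7-methoxy-2-[4-methoxy-3-(methoxymethoxy)phenyl]-5-(methoxymethoxy)-6-(3-methylbut-2-en-1-yl)-4-oxochromane-3-carboxylate
Conditions: N-pentafluorophenyl cis-aminoindanol-derived triazolium tetrafluoroborate (15 mol%, the enantiomer that favours the required 2R configuration), i-Pr2NEt (30 mol%), toluene, 0 °C to rt
Reagents that add atoms: none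
Why: Proposed new method: the carbene freed from the triazolium salt adds to the ring A formyl group, proton transfer gives the nucleophilic enaminol, and this acyl anion equivalent attacks the C3 keto group of the keto ester to form C3–C4 before the carbene is expelled; the closest known reaction types are the carbene-catalysed intramolecular aldehyde–ketone crossed benzoin that gives 3-hydroxychroman-4-ones and the intermolecular dynamic kinetic crossed benzoin of beta-stereogenic alpha-keto esters. Ring C closes in a 6-exo-trig mode. C2 is controlled by the chiral carbene, which should cyclise one enantiomer of 17 much faster than the other while the amine interconverts the two through the enol of the keto ester, C2–H being benzylic, alpha-oxy and alpha to the keto group. C3 follows from the face of the ketone exposed when the C2 aryl group sits pseudo-equatorial in the cyclic transition state, and is reset in step 10. The step needs acyl anion addition to win over enolate chemistry: the ketone cannot become an acyl anion, the keto ester is the most electrophilic carbonyl, the formyl group is deactivated toward aldol attack by three oxygen donors, and a five-membered aldol adduct with a fully substituted C2 cannot dehydrate and can revert. A keto ester is placed at C3 in place of an aldehyde because the enaminol of an alpha-aryloxy aldehyde would expel the ring A phenoxide.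

Step 10
Reactants: 18 allyl (2R,3R)-3-hydroxy-7-methoxy-2-[4-methoxy-3-(methoxymethoxy)phenyl]-5-(methoxymethoxy)-6-(3-methylbut-2-en-1-yl)-4-oxochromane-3-carboxylate
Product: 21 (2R,3R)-3-hydroxy-7-methoxy-2-[4-methoxy-3-(methoxymethoxy)phenyl]-5-(methoxymethoxy)-6-(3-methylbut-2-en-1-yl)chroman-4-one, via beta-keto acid 19 (not isolated), via enediol 20 (not isolated)
Conditions: Pd(PPh3)4 (zerovalent palladium, 5 mol%), morpholine (5 equiv), degassed THF, rt then 40 °C; pH 4 buffer work-up
Reagents that add atoms: none
Why: Tsuji–Trost deallylation (pi-allyl palladium captured by morpholine) gives the beta-keto acid, which decarboxylates to the enediol; ketonisation at C3 should place hydrogen so that the 3-hydroxyl and the C2 aryl group are both equatorial (2,3-trans, the more stable isomer), while C2 is untouched.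

Step 11
Reactants: 21 (2R,3R)-3-hydroxy-7-methoxy-2-[4-methoxy-3-(methoxymethoxy)phenyl]-5-(methoxymethoxy)-6-(3-methylbut-2-en-1-yl)chroman-4-one
Product: 22 (2R,3R)-3,5-dihydroxy-2-(3-hydroxy-4-methoxyphenyl)-7-methoxy-6-(3-methylbut-2-en-1-yl)chroman-4-one (CNP0146895.1)
Conditions: 3 M HCl, MeOH, 40 °C
Reagents that add atoms: none
Why: Acid-catalysed methanolysis of the two MOM acetals under mild conditions should spare the prenyl alkene and both stereocentres.

**Compound list**

1 | 2,4,6-trihydroxybenzaldehyde | O=Cc1c(O)cc(O)cc1O | starting material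
2 | 2,6-dihydroxy-4-methoxybenzaldehyde | O=Cc1c(O)cc(OC)cc1O | intermediate
3 | 2-hydroxy-4-methoxy-6-(methoxymethoxy)benzaldehyde | O=Cc1c(O)cc(OC)cc1OCOC | intermediate
4 | prenyl bromide (1-bromo-3-methylbut-2-ene) | CC(C)=CCBr | starting material
5 | 4-methoxy-2-(methoxymethoxy)-6-[(3-methylbut-2-en-1-yl)oxy]benzaldehyde | O=Cc1c(OCC=C(C)C)cc(OC)cc1OCOC | intermediate
6 | ortho dienone: 4-methoxy-2-(methoxymethoxy)-5-(2-methylbut-3-en-2-yl)-6-oxocyclohexa-1,3-diene-1-carbaldehyde (racemic, not isolated) | O=CC1=C(OCOC)C=C(OC)C(C(C)(C)C=C)C1=O | intermediate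
7 | para dienone: 4-methoxy-2-(methoxymethoxy)-3-(3-methylbut-2-en-1-yl)-6-oxocyclohexa-1,4-diene-1-carbaldehyde (racemic, not isolated) | O=CC1=C(OCOC)C(CC=C(C)C)C(OC)=CC1=O | intermediate
8 | 6-hydroxy-4-methoxy-2-(methoxymethoxy)-3-(3-methylbut-2-en-1-yl)benzaldehyde | O=Cc1c(O)cc(OC)c(CC=C(C)C)c1OCOC | intermediate
9 | isovanillin (3-hydroxy-4-methoxybenzaldehyde) | COc1ccc(C=O)cc1O | starting material
10 | 4-methoxy-3-(methoxymethoxy)benzaldehyde | COc1ccc(C=O)cc1OCOC | intermediate
11 | dichloroacetyl chloride | O=C(Cl)C(Cl)Cl | starting material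
12 | allyl alcohol | C=CCO | starting material
13 | allyl dichloroacetate | C=CCOC(=O)C(Cl)Cl | intermediate
14 | potassium alkoxide of allyl 2,2-dichloro-3-hydroxy-3-[4-methoxy-3-(methoxymethoxy)phenyl]propanoate (racemic, not isolated) | COc1ccc(C([O-])C(Cl)(Cl)C(=O)OCC=C)cc1OCOC.[K+] | intermediate
15 | allyl 2-chloro-3-[4-methoxy-3-(methoxymethoxy)phenyl]oxirane-2-carboxylate (racemic, not isolated) | COc1ccc(C2OC2(Cl)C(=O)OCC=C)cc1OCOC | intermediate
16 | allyl 3-chloro-3-[4-methoxy-3-(methoxymethoxy)phenyl]-2-oxopropanoate (racemic) | COc1ccc(C(Cl)C(=O)C(=O)OCC=C)cc1OCOC | intermediate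
17 | allyl 3-{[2-formyl-5-methoxy-3-(methoxymethoxy)-4-(3-methylbut-2-en-1-yl)phenyl]oxy}-3-[4-methoxy-3-(methoxymethoxy)phenyl]-2-oxopropanoate (racemic) | COc1ccc(C(Oc2cc(OC)c(CC=C(C)C)c(OCOC)c2C=O)C(=O)C(=O)OCC=C)cc1OCOC | intermediate
18 | allyl (2R,3R)-3-hydroxy-7-methoxy-2-[4-methoxy-3-(methoxymethoxy)phenyl]-5-(methoxymethoxy)-6-(3-methylbut-2-en-1-yl)-4-oxochromane-3-carboxylate | COc1ccc([C@H]2Oc3cc(OC)c(CC=C(C)C)c(OCOC)c3C(=O)[C@@]2(O)C(=O)OCC=C)cc1OCOC | intermediate
19 | (2R,3R)-3-hydroxy-7-methoxy-2-[4-methoxy-3-(methoxymethoxy)phenyl]-5-(methoxymethoxy)-6-(3-methylbut-2-en-1-yl)-4-oxochromane-3-carboxylic acid (as morpholinium salt, not isolated) | COc1ccc([C@H]2Oc3cc(OC)c(CC=C(C)C)c(OCOC)c3C(=O)[C@@]2(O)C(=O)O)cc1OCOC | intermediate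
20 | (2R)-7-methoxy-2-[4-methoxy-3-(methoxymethoxy)phenyl]-5-(methoxymethoxy)-6-(3-methylbut-2-en-1-yl)-2H-chromene-3,4-diol (not isolated) | COc1ccc([C@H]2Oc3cc(OC)c(CC=C(C)C)c(OCOC)c3C(O)=C2O)cc1OCOC | intermediate
21 | (2R,3R)-3-hydroxy-7-methoxy-2-[4-methoxy-3-(methoxymethoxy)phenyl]-5-(methoxymethoxy)-6-(3-methylbut-2-en-1-yl)chroman-4-one | COc1ccc([C@H]2Oc3cc(OC)c(CC=C(C)C)c(OCOC)c3C(=O)[C@@H]2O)cc1OCOC | intermediate
22 | (2R,3R)-3,5-dihydroxy-2-(3-hydroxy-4-methoxyphenyl)-7-methoxy-6-(3-methylbut-2-en-1-yl)chroman-4-one | COc1ccc([C@H]2Oc3cc(OC)c(CC=C(C)C)c(O)c3C(=O)[C@@H]2O)cc1O | target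

**Step count and risks**

Total steps: 11. Longest linear sequence: 8 steps (steps 1–4 and 8–11).

Steps most likely to fail:

1. Step 9 (carries the label). The carbene may add only slowly to a formyl group flanked by two ortho oxygen substituents. The readily formed enolate at C2 may close onto the aldehyde in an aldol reaction instead, and the catalyst may discriminate poorly between the two enantiomers of 17. The fallback uses known chemistry, sets out from 8 (with 10) and returns at 21. Phenol 8 is O-allylated (allyl bromide, K2CO3, DMF) to 6-(allyloxy)-4-methoxy-2-(methoxymethoxy)-3-(3-methylbut-2-en-1-yl)benzaldehyde F1. MeMgBr gives the secondary carbinol F2, and Dess–Martin periodinane oxidises it to the acetophenone F3. Claisen–Schmidt condensation with 10 (KOH, EtOH) gives the E-chalcone F4. Juliá–Colonna epoxidation (poly-L-leucine, urea–hydrogen peroxide, DBU, THF; poly-D-leucine if the sense is the opposite) should give the (αR,βS)-epoxy ketone F5. Pd(PPh3)4 with morpholine removes the allyl ether to give the 2'-hydroxy epoxy ketone F6. On exposure to PPTS in CH2Cl2 this should close 6-endo at the anisyl-activated benzylic carbon with inversion, giving 21.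

2. Step 8. Under carbonate the chloro keto ester may enolise and self-condense, and the acidic C2–H of the product may start an aldol closure onto the neighbouring formyl group before isolation. The fallback sets out from 10 (with 8) and returns at 17. A Darzens condensation of 10 with allyl chloroacetate (KOt-Bu, THF) gives the racemic trans glycidic ester F7. Phenol 8 opens it at the benzylic carbon (Cs2CO3, DMF, 60 °C) to the racemic alpha-hydroxy ester F8, and Dess–Martin periodinane then oxidises the carbinol under non-basic conditions to 17.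

3. Step 10. The amine may open ring C through the C3 enolate, which would erode C2 or lead to a diketone. The enediol may be oxidised by traces of air, or it may capture the pi-allyl palladium species. The fallback sets out from 18 and returns at 22, with the end game inverted so that no base is present when the enediol forms. Methanolic HCl (40 °C) first cleaves both MOM ethers to the 5,3'-dihydroxy allyl ester F9. Pd(PPh3)4 with dimedone as a neutral allyl acceptor (THF, rt to 40 °C) then gives the beta-keto acid F10. This decarboxylates to the enediol F11, which ketonises to 22 with the C4 carbonyl chelated by the free 5-hydroxyl.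

**Further compounds**

F1 | step 9 | 6-(allyloxy)-4-methoxy-2-(methoxymethoxy)-3-(3-methylbut-2-en-1-yl)benzaldehyde | O=Cc1c(OCC=C)cc(OC)c(CC=C(C)C)c1OCOC
F2 | step 9 | 1-[6-(allyloxy)-4-methoxy-2-(methoxymethoxy)-3-(3-methylbut-2-en-1-yl)phenyl]ethanol (racemic) | CC(O)c1c(OCC=C)cc(OC)c(CC=C(C)C)c1OCOC
F3 | step 9 | 1-[6-(allyloxy)-4-methoxy-2-(methoxymethoxy)-3-(3-methylbut-2-en-1-yl)phenyl]ethanone | CC(=O)c1c(OCC=C)cc(OC)c(CC=C(C)C)c1OCOC
F4 | step 9 | (E)-1-[6-(allyloxy)-4-methoxy-2-(methoxymethoxy)-3-(3-methylbut-2-en-1-yl)phenyl]-3-[4-methoxy-3-(methoxymethoxy)phenyl]prop-2-en-1-one | COc1ccc(/C=C/C(=O)c2c(OCC=C)cc(OC)c(CC=C(C)C)c2OCOC)cc1OCOC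
F5 | step 9 | [6-(allyloxy)-4-methoxy-2-(methoxymethoxy)-3-(3-methylbut-2-en-1-yl)phenyl]{(2R,3S)-3-[4-methoxy-3-(methoxymethoxy)phenyl]oxiran-2-yl}methanone | COc1ccc([C@@H]2O[C@H]2C(=O)c3c(OCC=C)cc(OC)c(CC=C(C)C)c3OCOC)cc1OCOC
F6 | step 9 | [6-hydroxy-4-methoxy-2-(methoxymethoxy)-3-(3-methylbut-2-en-1-yl)phenyl]{(2R,3S)-3-[4-methoxy-3-(methoxymethoxy)phenyl]oxiran-2-yl}methanone | COc1ccc([C@@H]2O[C@H]2C(=O)c3c(O)cc(OC)c(CC=C(C)C)c3OCOC)cc1OCOC
F7 | step 8 | allyl trans-3-[4-methoxy-3-(methoxymethoxy)phenyl]oxirane-2-carboxylate (racemic) | COc1ccc(C2OC2C(=O)OCC=C)cc1OCOC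
F8 | step 8 | allyl 3-{[2-formyl-5-methoxy-3-(methoxymethoxy)-4-(3-methylbut-2-en-1-yl)phenyl]oxy}-2-hydroxy-3-[4-methoxy-3-(methoxymethoxy)phenyl]propanoate (racemic) | COc1ccc(C(Oc2cc(OC)c(CC=C(C)C)c(OCOC)c2C=O)C(O)C(=O)OCC=C)cc1OCOC
F9 | step 10 | allyl (2R,3R)-3,5-dihydroxy-2-(3-hydroxy-4-methoxyphenyl)-7-methoxy-6-(3-methylbut-2-en-1-yl)-4-oxochromane-3-carboxylate | COc1ccc([C@H]2Oc3cc(OC)c(CC=C(C)C)c(O)c3C(=O)[C@@]2(O)C(=O)OCC=C)cc1O
F10 | step 10 | (2R,3R)-3,5-dihydroxy-2-(3-hydroxy-4-methoxyphenyl)-7-methoxy-6-(3-methylbut-2-en-1-yl)-4-oxochromane-3-carboxylic acid | COc1ccc([C@H]2Oc3cc(OC)c(CC=C(C)C)c(O)c3C(=O)[C@@]2(O)C(=O)O)cc1O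
F11 | step 10 | (2R)-2-(3-hydroxy-4-methoxyphenyl)-7-methoxy-6-(3-methylbut-2-en-1-yl)-2H-chromene-3,4,5-triol | COc1ccc([C@H]2Oc3cc(OC)c(CC=C(C)C)c(O)c3C(O)=C2O)cc1O
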